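A butenolide is cyclised by hydrogen-atom transfer to form the C1–C6 bond; the cis ring fusion this creates is then used, through a C7 selenide, to set C8 before the C6=C7 alkene is restored. Everything rests on cutting the C1–C6 bond of the cyclohexane (carotenoid numbering): it joins the gem-dimethyl carbon C1 to C6, which sits beside the quaternary ether carbon C5. The radical cyclisation makes this bond, closes the six-membered ring and sets C6 in one operation, using the C6=C7 alkene of a C5–C8 butenolide as acceptor; the C5 anchor forces cis fusion. The precursor is a 5-methylbutenolide whose C5 side chain carries the C3 silyl ether and an isopropenyl terminus. Wittig chemistry builds the polyene.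

Key step: step 8

Remark: the target is read as (3R,5R,8R), all-E, with the C3 oxygen cis to the ring oxygen and the C8 side chain anti to the C5 methyl; carotenoid locants (ring C1–C8, chain C9–C8') are used throughout, Ipc = isopinocampheyl, and compounds 1, 17 and 27 and all reagents are taken to be commercial.

Step 1
Reactants: 1 (S)-2-methylglycidol
Product: 2 (R)-triethyl[(2-methyloxiran-2-yl)methoxy]silane
Conditions: TESCl, imidazole, CH2Cl2, 0 °C
Reagents that add atoms: chlorotriethylsilane, CC[Si](Cl)(CC)CC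
Why: Chlorosilane–imidazole silylation of the primary alcohol is routine and, unlike alkoxide-based etherification, gives no opening for the degenerate Payne rearrangement that would racemise the epoxy alcohol, so the quaternary centre (future C5) is carried through unchanged.

Step 2
Reactants: 2 epoxy silyl ether
Product: 3 (R)-2-methyl-1-[(triethylsilyl)oxy]pent-4-en-2-ol
Conditions: CH2=CHMgBr, CuI (10 mol %), THF, −40 to −10 °C; aq NH4Cl
Reagents that add atoms: vinylmagnesium bromide, C=C[Mg]Br
Why: Copper-catalysed Grignard opening of the 2,2-disubstituted epoxide (SN2) should occur at the unhindered CH2, which becomes C4, so the tertiary carbinol C5 is formed without touching its configuration.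

Step 3
Reactants: 3 homoallylic tertiary alcohol
Product: 5 (R)-3-hydroxy-3-methyl-4-[(triethylsilyl)oxy]butanal, via secondary ozonide 4 (not isolated)
Conditions: O3, CH2Cl2, −78 °C; then PPh3, −78 to 23 °C
Reagents that add atoms: ozone, [O-][O+]=O
Why: Ozonolysis with phosphine work-up cleaves the only alkene under neutral conditions and should deliver the β-hydroxy aldehyde (C3) with the silyl ether and the tertiary alcohol intact.

Step 4
Reactants: 5 β-hydroxy aldehyde
Product: 6 (2R,4R)-2,6-dimethyl-1-[(triethylsilyl)oxy]hept-6-ene-2,4-diol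
Conditions: (+)-Ipc2BOMe, CH2=C(CH3)CH2MgCl, Et2O, −78 °C; then 5, −78 °C; then NaBO3, THF/H2O, 23 °C
Reagents that add atoms: 2-methylallylmagnesium chloride, CC(=C)C[Mg]Cl
Why: Brown methallylation (allylboration through a closed chair transition state) is reagent-controlled, so the (+)-Ipc2B reagent should add to the Re face of the aldehyde and set C3 as R, placing the C3 and C5 oxygens 1,3-syn, while an excess of the borane allows for slow reaction with the hindered tertiary hydroxyl.

Step 5
Reactants: 6 diol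
Product: 7 (2R,4R)-4-[(tert-butyldimethylsilyl)oxy]-2,6-dimethyl-1-[(triethylsilyl)oxy]hept-6-en-2-ol
Conditions: TBSCl, imidazole, DMF, 23 °C
Reagents that add atoms: tert-butylchlorodimethylsilane, CC(C)(C)[Si](C)(C)Cl
Why: Silylation with TBSCl and imidazole distinguishes the secondary C3 hydroxyl from the tertiary C5 hydroxyl on steric grounds.

Step 6
Reactants: 7 bis-silyl ether
Product: 9 (2R,4R)-4-[(tert-butyldimethylsilyl)oxy]-2-hydroxy-2,6-dimethylhept-6-enal, via alkoxysulfonium salt 8 (not isolated)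
Conditions: (COCl)2, DMSO, CH2Cl2, −78 to −40 °C; then Et3N, −78 to 0 °C
Reagents that add atoms: none
Why: Under Swern conditions a primary triethylsilyl ether is converted directly into the alkoxysulfonium salt and oxidised to the aldehyde (Swern oxidation with in situ desilylation), whereas the secondary TBS ether and the non-oxidisable tertiary alcohol should be left alone.

Step 7
Reactants: 9 α-hydroxy aldehyde
Product: 11 (R)-5-{(R)-2-[(tert-butyldimethylsilyl)oxy]-4-methylpent-4-en-1-yl}-5-methylfuran-2(5H)-one, via acyl ylide 10 (not isolated)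
Conditions: Ph3P=C=C=O, toluene, 90 °C
Reagents that add atoms: (triphenylphosphoranylidene)ketene, O=C=C=P(c1ccccc1)(c1ccccc1)c1ccccc1
Why: The tertiary hydroxyl adds across the cumulated ylide to give an ester-stabilised phosphorane that closes by intramolecular Wittig reaction on the neighbouring aldehyde, a known one-flask butenolide synthesis from α-hydroxy carbonyl compounds in which the new C6=C7 bond is cis by necessity.

Step 8
Reactants: 11 butenolide with isopropenyl side chain
Product: 12 (3aS,6R,7aR)-6-[(tert-butyldimethylsilyl)oxy]-4,4,7a-trimethylhexahydro-1-benzofuran-2(3H)-one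
Conditions: Fe(acac)3 (30 mol %), PhSiH3, EtOH/ethylene glycol, 60 °C
Reagents that add atoms: none
Why: Phenylsilane turns iron tris(acetylacetonate) into a transient iron hydride that hands a hydrogen atom to the unsubstituted carbon of the isopropenyl group, so the radical is born on the tertiary carbon C1 (Markovnikov sense); C1 then attacks C6, the β-carbon of the butenolide, and the resulting C7 radical next to the lactone carbonyl is reduced to the enolate and protonated by ethanol. The closest known reaction type is the metal-hydride hydrogen-atom-transfer olefin–enone reductive coupling (a radical Giese addition), here in its intramolecular form. The cyclohexane (C1–C6) closes in the 6-exo-trig mode through an early, chair-like transition state that tolerates the two quaternary neighbours and keeps the C3 silyloxy group equatorial. The one new stereocentre, C6, is dictated by the C5 stereocentre: the four-atom tether C2–C5 can reach only the butenolide face that bears C4, so the 6,5-fusion is necessarily cis (6S). The step needs hydrogen-atom transfer to the isopropenyl group and not to the butenolide, and ring closure ahead of radical quenching; the first follows from the electron-rich 1,1-disubstituted alkene against the electron-poor conjugated one, the second from the polarity match of a nucleophilic tertiary radical with an acceptor held six atoms away.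

Step 9
Reactants: 12 cis-fused lactone
Product: 14 (3R,3aS,6R,7aR)-6-[(tert-butyldimethylsilyl)oxy]-4,4,7a-trimethyl-3-(phenylselanyl)hexahydro-1-benzofuran-2(3H)-one, via lithium enolate 13 (not isolated)
Conditions: LiN(i-Pr)2, THF, −78 °C; then PhSeBr, −78 °C
Reagents that add atoms: benzeneselenenyl bromide, Br[Se]c1ccccc1
Why: Selenenylation of the lactone enolate: the electrophile should approach C7 on the convex face of the cis-fused bicycle, anti to the quaternary C1 on the neighbouring carbon, which puts selenium cis to H6 (7R), the arrangement needed both to steer C8 and for the later syn-elimination.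

Step 10
Reactants: 14 α-selanyl lactone
Product: 16 (3R,3aS,6R,7aR)-6-[(tert-butyldimethylsilyl)oxy]-4,4,7a-trimethyl-3-(phenylselanyl)octahydro-1-benzofuran-2-yl acetate (both C2 epimers), via aluminium lactolate 15 (not isolated)
Conditions: (i-Bu)2AlH, CH2Cl2, −78 °C; then pyridine, DMAP, Ac2O, −78 to −20 °C
Reagents that add atoms: acetic anhydride, CC(=O)OC(C)=O
Why: Reduction with (i-Bu)2AlH at −78 °C stops at the aluminium lactolate, which is acetylated in the same flask (one-pot reductive acetylation of a lactone), so the ionisable C8 acetate should be obtained without ring opening and without disturbing C7.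

Step 11
Reactants: 17 but-2-yn-1-ol
Product: 18 tert-butyl(but-2-yn-1-yloxy)diphenylsilane
Conditions: TBDPSCl, imidazole, CH2Cl2, 23 °C
Reagents that add atoms: tert-butylchlorodiphenylsilane, CC(C)(C)[Si](Cl)(c1ccccc1)c1ccccc1
Why: Standard silylation of a primary propargylic alcohol; the bulky, acid-tolerant TBDPS group is chosen to survive BF3·OEt2 later.

Step 12
Reactants: 18 propargylic silyl ether
Product: 19 (Z)-tert-butyldiphenyl{[3-(4,4,5,5-tetramethyl-1,3,2-dioxaborolan-2-yl)but-2-en-1-yl]oxy}silane (boron trans to the CH2O group)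
Conditions: CuCl (5 mol %), Xantphos, NaOt-Bu (10 mol %), B2pin2, MeOH, THF, 23 °C
Reagents that add atoms: bis(pinacolato)diboron, CC1(C)OB(OC1(C)C)B1OC(C)(C)C(C)(C)O1
Why: Copper-catalysed borylcupration–protonation (formal syn-hydroboration) of an internal propargylic ether should place boron on the alkyne carbon remote from the CH2O group and hydrogen cis to it, which fixes the geometry of the future C9=C10 bond (boron trans to C11).

Step 13
Reactants: 19 alkenyl pinacol boronate
Product: 20 potassium (Z)-{4-[(tert-butyldiphenylsilyl)oxy]but-2-en-2-yl}trifluoroborate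
Conditions: KHF2, MeOH/H2O, 23 °C
Reagents that add atoms: potassium hydrogen difluoride, [K+].[F-].F
Why: Conversion of a pinacol boronate into the trifluoroborate salt with KHF2 is routine and retains the alkene geometry.

Step 14
Reactants: 16 selanyl lactol acetate; 20 alkenyltrifluoroborate
Product: 21 (2S,3R,3aS,6R,7aR)-6-[(tert-butyldimethylsilyl)oxy]-2-{(E)-4-[(tert-butyldiphenylsilyl)oxy]but-2-en-2-yl}-4,4,7a-trimethyl-3-(phenylselanyl)octahydro-1-benzofuran
Conditions: BF3·OEt2, CH2Cl2/MeCN, −40 to 0 °C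
Reagents that add atoms: none
Why: Lewis-acid-promoted addition of an alkenyltrifluoroborate to a cyclic oxocarbenium ion (C-glycosylation type) transfers the alkenyl group with retention of its geometry, and the phenylselanyl group on the convex face at C7 (shielding plus seleniranium participation, the 1,2-trans rule of 2-selanyl furanosyl donors) should direct the new C8–C9 bond to the opposite face, syn to C4 and anti to the C5 methyl, which is the 8R arrangement of the target and could not be expected from the planar dihydrofuranyl cation, whose faces differ only by CH3 against CH2.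

Step 15
Reactants: 21 C8-alkenyl selenide
Product: 23 (2R,6R,7aR)-6-[(tert-butyldimethylsilyl)oxy]-2-{(E)-4-[(tert-butyldiphenylsilyl)oxy]but-2-en-2-yl}-4,4,7a-trimethyl-2,4,5,6,7,7a-hexahydro-1-benzofuran, via selenoxide 22 (not isolated)
Conditions: mCPBA, CH2Cl2, −78 °C; then i-Pr2NH, −78 to 23 °C
Reagents that add atoms: none
Why: Selenide oxidation at −78 °C is far faster than alkene epoxidation, and the selenoxide should undergo syn-elimination toward H6 (cis to selenium) and away from the oxygen-bearing C8, the usual regiochemistry of β-oxygenated selenoxides, which restores C6=C7 and leaves C8 untouched.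

Step 16
Reactants: 23 bis-silyl ether
Product: 24 (2R,6R,7aR)-2-[(E)-4-hydroxybut-2-en-2-yl]-4,4,7a-trimethyl-2,4,5,6,7,7a-hexahydro-1-benzofuran-6-ol
Conditions: Bu4NF, THF, 0 to 23 °C
Reagents that add atoms: none
Why: Fluoride-mediated desilylation removes both silyl ethers under non-acidic conditions that cannot ionise the bis-allylic C8–O bond.

Step 17
Reactants: 24 diol
Product: 26 {(E)-3-[(2R,6R,7aR)-6-hydroxy-4,4,7a-trimethyl-2,4,5,6,7,7a-hexahydro-1-benzofuran-2-yl]but-2-en-1-yl}triphenylphosphonium bromide, via allylic bromide 25 (not isolated)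
Conditions: NBS, Me2S, CH2Cl2, −20 to 0 °C; then PPh3, EtOAc, 23 °C
Reagents that add atoms: N-bromosuccinimide, O=C1CCC(=O)N1Br; triphenylphosphine, c1ccc(cc1)P(c1ccccc1)c1ccccc1
Why: Corey–Kim-type bromination with the NBS–Me2S complex should convert only the allylic alcohol into the bromide under neutral conditions (the saturated C3 alcohol returns unchanged), and SN2 quaternisation with PPh3 gives the allylic phosphonium salt without the acid that would epimerise C8.

Step 18
Reactants: 27 (2E,4E,6E)-2,7-dimethylocta-2,4,6-trienedial (used in excess)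
Product: 28 (2E,4E,6E,8E)-N-methoxy-N,4,9-trimethyl-10-oxodeca-2,4,6,8-tetraenamide
Conditions: (EtO)2P(O)CH2C(O)N(OMe)Me, NaH, THF, 0 °C
Reagents that add atoms: diethyl {2-[methoxy(methyl)amino]-2-oxoethyl}phosphonate, CCOP(=O)(CC(=O)N(C)OC)OCC
Why: Horner–Wadsworth–Emmons olefination of an excess of the symmetrical dialdehyde with the Weinreb-amide phosphonate should give the mono-adduct with E geometry, the amide serving as a latent C10' aldehyde that is inert to ylides.

Step 19
Reactants: 26 C15 phosphonium bromide; 28 aldehyde amide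
Product: 30 (2E,4E,6E,8E,10E,12E)-13-[(2R,6R,7aR)-6-hydroxy-4,4,7a-trimethyl-2,4,5,6,7,7a-hexahydro-1-benzofuran-2-yl]-N-methoxy-N,4,9-trimethyltetradeca-2,4,6,8,10,12-hexaenamide, via phosphorus ylide 29 (not isolated)
Conditions: NaOMe, MeOH/CH2Cl2, 0 to 23 °C; then EtOAc, reflux, dark
Reagents that add atoms: none
Why: Wittig olefination of the allylic ylide, generated with methoxide in the presence of the aldehyde, forms C11=C12 (the C15-phosphonium plus polyenal coupling of carotenoid chemistry), tolerates the free hydroxyl, and any 11Z isomer, a sterically hindered cis-alkene, should isomerise to E on heating.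

Step 20
Reactants: 30 polyene Weinreb amide
Product: 31 (2E,4E,6E,8E,10E,12E)-13-[(2R,6R,7aR)-6-hydroxy-4,4,7a-trimethyl-2,4,5,6,7,7a-hexahydro-1-benzofuran-2-yl]-4,9-dimethyltetradeca-2,4,6,8,10,12-hexaenal
Conditions: (i-Bu)2AlH, THF, −78 °C; aqueous potassium sodium tartrate
Reagents that add atoms: none
Why: Reduction of an α,β-unsaturated Weinreb amide with (i-Bu)2AlH stops at the chelated tetrahedral intermediate and releases the enal on neutral tartrate work-up, with no acid to endanger C8.

Step 21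
Reactants: 31 C27 polyenal
Product: 32 (2E,4E,6E,8E,10E,12E,14E)-15-[(2R,6R,7aR)-6-hydroxy-4,4,7a-trimethyl-2,4,5,6,7,7a-hexahydro-1-benzofuran-2-yl]-2,6,11-trimethylhexadeca-2,4,6,8,10,12,14-heptaenal (CNP0118413.1)
Conditions: Ph3P=C(CH3)CHO, toluene, 70 °C, dark
Reagents that add atoms: 2-(triphenylphosphoranylidene)propanal, CC(C=O)=P(c1ccccc1)(c1ccccc1)c1ccccc1
Why: Wittig reaction with the formyl-stabilised ylide is E-selective and should stop after one homologation because the α-methyl enal produced is more hindered and less electrophilic than the enal consumed, and the neutral conditions leave C8 and the polyene geometry intact.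

Compound list
1 | (S)-2-methylglycidol, [(2S)-2-methyloxiran-2-yl]methanol | OC[C@@]1(C)CO1 | starting material
2 | (R)-triethyl[(2-methyloxiran-2-yl)methoxy]silane | CC[Si](CC)(CC)OC[C@@]1(C)CO1 | intermediate
3 | (R)-2-methyl-1-[(triethylsilyl)oxy]pent-4-en-2-ol | C=CC[C@](O)(C)CO[Si](CC)(CC)CC | intermediate
4 | (2R)-2-methyl-1-(1,2,4-trioxolan-3-yl)-3-[(triethylsilyl)oxy]propan-2-ol (secondary ozonide, both epimers at the ring carbon) | C1OOC(C[C@](O)(C)CO[Si](CC)(CC)CC)O1 | intermediate
5 | (R)-3-hydroxy-3-methyl-4-[(triethylsilyl)oxy]butanal | O=CC[C@](O)(C)CO[Si](CC)(CC)CC | intermediate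
6 | (2R,4R)-2,6-dimethyl-1-[(triethylsilyl)oxy]hept-6-ene-2,4-diol | C=C(C)C[C@@H](O)C[C@](O)(C)CO[Si](CC)(CC)CC | intermediate
7 | (2R,4R)-4-[(tert-butyldimethylsilyl)oxy]-2,6-dimethyl-1-[(triethylsilyl)oxy]hept-6-en-2-ol | C=C(C)C[C@@H](O[Si](C)(C)C(C)(C)C)C[C@](O)(C)CO[Si](CC)(CC)CC | intermediate
8 | {[(2R,4R)-4-[(tert-butyldimethylsilyl)oxy]-2-hydroxy-2,6-dimethylhept-6-en-1-yl]oxy}dimethylsulfonium chloride | C=C(C)C[C@@H](O[Si](C)(C)C(C)(C)C)C[C@](O)(C)CO[S+](C)C.[Cl-] | intermediate
9 | (2R,4R)-4-[(tert-butyldimethylsilyl)oxy]-2-hydroxy-2,6-dimethylhept-6-enal | C=C(C)C[C@@H](O[Si](C)(C)C(C)(C)C)C[C@](O)(C)C=O | intermediate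
10 | (2R,4R)-4-[(tert-butyldimethylsilyl)oxy]-2,6-dimethyl-1-oxohept-6-en-2-yl (triphenylphosphoranylidene)acetate | C=C(C)C[C@@H](O[Si](C)(C)C(C)(C)C)C[C@](C)(C=O)OC(=O)C=P(c1ccccc1)(c1ccccc1)c1ccccc1 | intermediate
11 | (R)-5-{(R)-2-[(tert-butyldimethylsilyl)oxy]-4-methylpent-4-en-1-yl}-5-methylfuran-2(5H)-one | C=C(C)C[C@@H](O[Si](C)(C)C(C)(C)C)C[C@]1(C)C=CC(=O)O1 | intermediate
12 | (3aS,6R,7aR)-6-[(tert-butyldimethylsilyl)oxy]-4,4,7a-trimethylhexahydro-1-benzofuran-2(3H)-one (cis-fused) | O=C1C[C@H]2C(C)(C)C[C@@H](O[Si](C)(C)C(C)(C)C)C[C@@]2(C)O1 | intermediate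
13 | lithium (3aS,6R,7aR)-6-[(tert-butyldimethylsilyl)oxy]-4,4,7a-trimethyl-3a,4,5,6,7,7a-hexahydro-1-benzofuran-2-olate | [Li+].[O-]C1=C[C@H]2C(C)(C)C[C@@H](O[Si](C)(C)C(C)(C)C)C[C@@]2(C)O1 | intermediate
14 | (3R,3aS,6R,7aR)-6-[(tert-butyldimethylsilyl)oxy]-4,4,7a-trimethyl-3-(phenylselanyl)hexahydro-1-benzofuran-2(3H)-one (Se cis to H-3a) | O=C1[C@H]([Se]c3ccccc3)[C@H]2C(C)(C)C[C@@H](O[Si](C)(C)C(C)(C)C)C[C@@]2(C)O1 | intermediate
15 | {[(3R,3aS,6R,7aR)-6-[(tert-butyldimethylsilyl)oxy]-4,4,7a-trimethyl-3-(phenylselanyl)octahydro-1-benzofuran-2-yl]oxy}diisobutylalane (both C2 epimers) | CC(C)C[Al](CC(C)C)OC1[C@H]([Se]c3ccccc3)[C@H]2C(C)(C)C[C@@H](O[Si](C)(C)C(C)(C)C)C[C@@]2(C)O1 | intermediate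
16 | (3R,3aS,6R,7aR)-6-[(tert-butyldimethylsilyl)oxy]-4,4,7a-trimethyl-3-(phenylselanyl)octahydro-1-benzofuran-2-yl acetate (both C2 epimers) | CC(=O)OC1[C@H]([Se]c3ccccc3)[C@H]2C(C)(C)C[C@@H](O[Si](C)(C)C(C)(C)C)C[C@@]2(C)O1 | intermediate
17 | but-2-yn-1-ol | CC#CCO | starting material
18 | tert-butyl(but-2-yn-1-yloxy)diphenylsilane | CC#CCO[Si](c1ccccc1)(c1ccccc1)C(C)(C)C | intermediate
19 | (Z)-tert-butyldiphenyl{[3-(4,4,5,5-tetramethyl-1,3,2-dioxaborolan-2-yl)but-2-en-1-yl]oxy}silane | C/C(=C\CO[Si](c1ccccc1)(c1ccccc1)C(C)(C)C)B1OC(C)(C)C(C)(C)O1 | intermediate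
20 | potassium (Z)-{4-[(tert-butyldiphenylsilyl)oxy]but-2-en-2-yl}trifluoroborate | C/C(=C\CO[Si](c1ccccc1)(c1ccccc1)C(C)(C)C)[B-](F)(F)F.[K+] | intermediate
21 | (2S,3R,3aS,6R,7aR)-6-[(tert-butyldimethylsilyl)oxy]-2-{(E)-4-[(tert-butyldiphenylsilyl)oxy]but-2-en-2-yl}-4,4,7a-trimethyl-3-(phenylselanyl)octahydro-1-benzofuran | C/C(=C\CO[Si](c4ccccc4)(c4ccccc4)C(C)(C)C)[C@H]1[C@H]([Se]c3ccccc3)[C@H]2C(C)(C)C[C@@H](O[Si](C)(C)C(C)(C)C)C[C@@]2(C)O1 | intermediate
22 | Se-oxide of 21 (either configuration at selenium) | C/C(=C\CO[Si](c4ccccc4)(c4ccccc4)C(C)(C)C)[C@H]1[C@H]([Se](=O)c3ccccc3)[C@H]2C(C)(C)C[C@@H](O[Si](C)(C)C(C)(C)C)C[C@@]2(C)O1 | intermediate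
23 | (2R,6R,7aR)-6-[(tert-butyldimethylsilyl)oxy]-2-{(E)-4-[(tert-butyldiphenylsilyl)oxy]but-2-en-2-yl}-4,4,7a-trimethyl-2,4,5,6,7,7a-hexahydro-1-benzofuran | C/C(=C\CO[Si](c4ccccc4)(c4ccccc4)C(C)(C)C)[C@H]1C=C2C(C)(C)C[C@@H](O[Si](C)(C)C(C)(C)C)C[C@@]2(C)O1 | intermediate
24 | (2R,6R,7aR)-2-[(E)-4-hydroxybut-2-en-2-yl]-4,4,7a-trimethyl-2,4,5,6,7,7a-hexahydro-1-benzofuran-6-ol | C/C(=C\CO)[C@H]1C=C2C(C)(C)C[C@@H](O)C[C@@]2(C)O1 | intermediate
25 | (2R,6R,7aR)-2-[(E)-4-bromobut-2-en-2-yl]-4,4,7a-trimethyl-2,4,5,6,7,7a-hexahydro-1-benzofuran-6-ol | C/C(=C\CBr)[C@H]1C=C2C(C)(C)C[C@@H](O)C[C@@]2(C)O1 | intermediate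
26 | {(E)-3-[(2R,6R,7aR)-6-hydroxy-4,4,7a-trimethyl-2,4,5,6,7,7a-hexahydro-1-benzofuran-2-yl]but-2-en-1-yl}triphenylphosphonium bromide | C/C(=C\C[P+](c3ccccc3)(c3ccccc3)c3ccccc3)[C@H]1C=C2C(C)(C)C[C@@H](O)C[C@@]2(C)O1.[Br-] | intermediate
27 | (2E,4E,6E)-2,7-dimethylocta-2,4,6-trienedial | C\C(C=O)=C/C=C/C=C(\C)C=O | starting material
28 | (2E,4E,6E,8E)-N-methoxy-N,4,9-trimethyl-10-oxodeca-2,4,6,8-tetraenamide | CON(C)C(=O)/C=C/C(C)=C/C=C/C=C(\C)C=O | intermediate
29 | {(E)-3-[(2R,6R,7aR)-6-hydroxy-4,4,7a-trimethyl-2,4,5,6,7,7a-hexahydro-1-benzofuran-2-yl]but-2-en-1-ylidene}triphenylphosphorane | C/C(=C\C=P(c3ccccc3)(c3ccccc3)c3ccccc3)[C@H]1C=C2C(C)(C)C[C@@H](O)C[C@@]2(C)O1 | intermediate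
30 | (2E,4E,6E,8E,10E,12E)-13-[(2R,6R,7aR)-6-hydroxy-4,4,7a-trimethyl-2,4,5,6,7,7a-hexahydro-1-benzofuran-2-yl]-N-methoxy-N,4,9-trimethyltetradeca-2,4,6,8,10,12-hexaenamide | CON(C)C(=O)/C=C/C(C)=C/C=C/C=C(C)/C=C/C=C(\C)[C@H]1C=C2C(C)(C)C[C@@H](O)C[C@@]2(C)O1 | intermediate
31 | (2E,4E,6E,8E,10E,12E)-13-[(2R,6R,7aR)-6-hydroxy-4,4,7a-trimethyl-2,4,5,6,7,7a-hexahydro-1-benzofuran-2-yl]-4,9-dimethyltetradeca-2,4,6,8,10,12-hexaenal | O=C/C=C/C(C)=C/C=C/C=C(C)/C=C/C=C(\C)[C@H]1C=C2C(C)(C)C[C@@H](O)C[C@@]2(C)O1 | intermediate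
32 | (2E,4E,6E,8E,10E,12E,14E)-15-[(2R,6R,7aR)-6-hydroxy-4,4,7a-trimethyl-2,4,5,6,7,7a-hexahydro-1-benzofuran-2-yl]-2,6,11-trimethylhexadeca-2,4,6,8,10,12,14-heptaenal; (3R,5R,8R)-5,8-epoxy-3-hydroxy-5,8-dihydro-8'-apo-β-caroten-8'-al | C\C(C=O)=C/C=C/C(C)=C/C=C/C=C(C)/C=C/C=C(\C)[C@H]1C=C2C(C)(C)C[C@@H](O)C[C@@]2(C)O1 | target

Total step count: 21. Longest linear sequence: 17 steps (steps 1–10, 14–17 and 19–21, from 1 to 32).

Steps most likely to fail

Step 14. The phenylselanyl group may be transferred from the seleniranium/oxocarbenium ion to the electron-rich alkenylborate (loss of selenium and formation of the enol ether), or capture on the hindered concave face may be slow enough for the silyl ethers to suffer under the Lewis acid. The fallback sets out from acetate 16 and uses a slim, hard alkynyl nucleophile, then builds the trisubstituted alkene stereospecifically. The dimethylaluminium acetylide from tert-butyldimethyl(prop-2-yn-1-yloxy)silane (n-BuLi, then Me2AlCl) should displace the acetate trans to selenium to give the C8-alkynyl selenide (2S,3R,3aS,6R,7aR)-6-[(tert-butyldimethylsilyl)oxy]-2-{3-[(tert-butyldimethylsilyl)oxy]prop-1-yn-1-yl}-4,4,7a-trimethyl-3-(phenylselanyl)octahydro-1-benzofuran F1. Oxidation and syn-elimination as in step 15 gives the dihydrofuran alkyne F2, and Bu4NF gives the propargylic diol F3. Hydroxyl-directed trans-hydroalumination with NaAlH2(OCH2CH2OCH3)2 followed by iodine gives the (Z)-iodoallylic alcohol F4. Negishi methylation (MeZnCl, Pd(PPh3)4) replaces iodine by methyl with retention and rejoins the route at diol 24.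

Step 8. The tertiary C1 radical may be quenched before it cyclises (net hydrogenation of the isopropenyl group), or the butenolide may be reduced by the metal hydride before the crowded C1–C6 bond can form. The fallback sets out from 11 and generates the same radical without any metal hydride in the cyclisation flask. Mukaiyama hydration (Co(acac)2, PhSiH3, O2, i-PrOH) gives the tertiary alcohol (R)-5-{(R)-2-[(tert-butyldimethylsilyl)oxy]-4-hydroxy-4-methylpentyl}-5-methylfuran-2(5H)-one F8. Methyl chlorooxoacetate (Et3N, DMAP) gives its methyl oxalate F9, and CsOH gives the caesium oxalate F10. Visible-light photoredox decarboxylation (Ir[dF(CF3)ppy]2(dtbbpy)PF6, blue light, DME/DMF/H2O) releases two CO2 and the C1 radical, which closes 6-exo onto C6 and rejoins the route at lactone 12.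

Step 15. The syn-elimination may take the allylic H8 instead of H6 (giving the 2,3-dihydrofuran enol ether), or elimination toward the hindered H6 may be slow enough to allow over-oxidation. The fallback sets out from selenide 14 and changes the order of events. Oxidation (H2O2, pyridine) at the lactone stage, where H6 is the only hydrogen available, gives the butenolide (6R,7aR)-6-[(tert-butyldimethylsilyl)oxy]-4,4,7a-trimethyl-5,6,7,7a-tetrahydro-1-benzofuran-2(4H)-one F5. One-pot reductive acetylation as in step 10 gives the planar dihydrofuranyl acetate F6, which is coupled with trifluoroborate 20 under the conditions of step 14. Because the two faces of this cation differ only by the C5 methyl against C4H2, both C8 epimers are expected; 23 is separated by chromatography from its C8 epimer F7 and the route is rejoined at 23.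

Further compounds
F1 | step 14 | (2S,3R,3aS,6R,7aR)-6-[(tert-butyldimethylsilyl)oxy]-2-{3-[(tert-butyldimethylsilyl)oxy]prop-1-yn-1-yl}-4,4,7a-trimethyl-3-(phenylselanyl)octahydro-1-benzofuran | CC(C)(C)[Si](C)(C)OCC#C[C@H]1[C@H]([Se]c3ccccc3)[C@H]2C(C)(C)C[C@@H](O[Si](C)(C)C(C)(C)C)C[C@@]2(C)O1
F2 | step 14 | (2R,6R,7aR)-6-[(tert-butyldimethylsilyl)oxy]-2-{3-[(tert-butyldimethylsilyl)oxy]prop-1-yn-1-yl}-4,4,7a-trimethyl-2,4,5,6,7,7a-hexahydro-1-benzofuran | CC(C)(C)[Si](C)(C)OCC#C[C@H]1C=C2C(C)(C)C[C@@H](O[Si](C)(C)C(C)(C)C)C[C@@]2(C)O1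
F3 | step 14 | (2R,6R,7aR)-2-(3-hydroxyprop-1-yn-1-yl)-4,4,7a-trimethyl-2,4,5,6,7,7a-hexahydro-1-benzofuran-6-ol | OCC#C[C@H]1C=C2C(C)(C)C[C@@H](O)C[C@@]2(C)O1
F4 | step 14 | (2R,6R,7aR)-2-[(Z)-3-hydroxy-1-iodoprop-1-en-1-yl]-4,4,7a-trimethyl-2,4,5,6,7,7a-hexahydro-1-benzofuran-6-ol | I/C(=C\CO)[C@H]1C=C2C(C)(C)C[C@@H](O)C[C@@]2(C)O1
F8 | step 8 | (R)-5-{(R)-2-[(tert-butyldimethylsilyl)oxy]-4-hydroxy-4-methylpentyl}-5-methylfuran-2(5H)-one | CC(C)(O)C[C@@H](O[Si](C)(C)C(C)(C)C)C[C@]1(C)C=CC(=O)O1
F9 | step 8 | methyl oxalate of F8: (R)-4-[(tert-butyldimethylsilyl)oxy]-2-methyl-5-[(R)-2-methyl-5-oxo-2,5-dihydrofuran-2-yl]pentan-2-yl methyl oxalate | COC(=O)C(=O)OC(C)(C)C[C@@H](O[Si](C)(C)C(C)(C)C)C[C@]1(C)C=CC(=O)O1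
F10 | step 8 | caesium oxalate of F8: caesium 2-({(R)-4-[(tert-butyldimethylsilyl)oxy]-2-methyl-5-[(R)-2-methyl-5-oxo-2,5-dihydrofuran-2-yl]pentan-2-yl}oxy)-2-oxoacetate | [Cs+].[O-]C(=O)C(=O)OC(C)(C)C[C@@H](O[Si](C)(C)C(C)(C)C)C[C@]1(C)C=CC(=O)O1
F5 | step 15 | (6R,7aR)-6-[(tert-butyldimethylsilyl)oxy]-4,4,7a-trimethyl-5,6,7,7a-tetrahydro-1-benzofuran-2(4H)-one | O=C1C=C2C(C)(C)C[C@@H](O[Si](C)(C)C(C)(C)C)C[C@@]2(C)O1
F6 | step 15 | (6R,7aR)-6-[(tert-butyldimethylsilyl)oxy]-4,4,7a-trimethyl-2,4,5,6,7,7a-hexahydro-1-benzofuran-2-yl acetate (both C2 epimers) | CC(=O)OC1C=C2C(C)(C)C[C@@H](O[Si](C)(C)C(C)(C)C)C[C@@]2(C)O1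
F7 | step 15 | (2S,6R,7aR)-6-[(tert-butyldimethylsilyl)oxy]-2-{(E)-4-[(tert-butyldiphenylsilyl)oxy]but-2-en-2-yl}-4,4,7a-trimethyl-2,4,5,6,7,7a-hexahydro-1-benzofuran (C8 epimer of 23) | C/C(=C\CO[Si](c4ccccc4)(c4ccccc4)C(C)(C)C)[C@@H]1C=C2C(C)(C)C[C@@H](O[Si](C)(C)C(C)(C)C)C[C@@]2(C)O1
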